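**Retrosynthetic overview**
- Target ⇐ semi-hydrogenation of a pent-2-ynyl side chain to the (Z)-alkene (last step).
- Tertiary acetate C–O ⇐ methyl ketone on the quaternary ring carbon by a Baeyer–Villiger 1,2-shift (the ring carbon migrates from C to O with retention; ionic, not pericyclic). The methyl ketone ⇐ a 1-(trimethylsilyl)ethenyl group via its epoxysilane, all in one oxidative cascade.
- Ring C=C ⇐ ketone dehydrogenation. Quaternary centre and the adjacent C–C bond ⇐ enantioselective conjugate addition of a 1-silylvinyl alane to a 3-alkylcyclopentenone, then anti propargylation of the enolate. The bulky silylvinyl group is the steric placeholder for the small acetoxy group, so the less stable cis-dialkyl arrangement is set kinetically.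
- 3-Alkylcyclopentenone ⇐ B-alkyl Suzuki coupling of a C8 ester chain (made by ester enolate alkylation) with a 3-halocyclopentenone.
- Rings: the only ring (the cyclopentenone) is bought; no ring is formed in the route.

Assumption: L1 is a chiral sulfonate-bearing 4,5-diphenylimidazolinium salt (carbene precursor); the antipode that gives the R quaternary centre is picked in a trial run with both antipodes.

Step 1
Reactants: 1 tert-butyl acetate; 2 6-bromohex-1-ene
Product: 4 tert-butyl oct-7-enoate, via lithium enolate 3 (not isolated)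
Conditions: LiN(i-Pr)2 (1.05 equiv), THF, −78 °C; then 2, HMPA, −78 °C → rt
Reagents that add atoms: none
Why: Ester enolate alkylation (SN2) of the lithium enolate of 1 with the unhindered primary bromide 2 gives the C8 chain with a terminal alkene for hydroboration; no stereocentre is formed.

Step 2
Reactants: 4 tert-butyl oct-7-enoate; 5 3-bromocyclopent-2-en-1-one
Product: 7 tert-butyl 8-(3-oxocyclopent-1-en-1-yl)octanoate, via alkylborane 6 (not isolated)
Conditions: 9-BBN-H (1.1 equiv), THF, 0 °C → rt; then 5, Pd(dppf)Cl2 (3 mol%), K3PO4 (3 M aq.), DMF, 50 °C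
Reagents that add atoms: none
Why: Anti-Markovnikov hydroboration followed by B-alkyl Suzuki–Miyaura coupling with the β-bromoenone joins the chain to the ring carbon that becomes the quaternary centre; the tert-butyl ester is inert and no stereocentre is formed.

Step 3
Reactants: 7 tert-butyl 8-(3-oxocyclopent-1-en-1-yl)octanoate; 8 ethynyltrimethylsilane; 9 1-bromopent-2-yne
Product: 13 tert-butyl 8-[(1R,2S)-3-oxo-2-(pent-2-yn-1-yl)-1-[1-(trimethylsilyl)ethenyl]cyclopentyl]octanoate, via vinylalane 10 (not isolated), via aluminium enolate 11 (not isolated), via aluminate enolate 12 (not isolated)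
Conditions: 8, i-Bu2AlH, hexane, 55 °C (gives 10); then 7, Cu(OTf)2 (5 mol%), L1 (6 mol%), THF, −78 → −30 °C; then MeLi, −78 °C; then 9, HMPA, −78 → −20 °C
Reagents that add atoms: none
Why: Hydroalumination puts Al on the silyl-bearing alkyne carbon, copper-catalysed enantioselective conjugate addition of the 1-silylvinyl group (carbene ligand from L1) sets the quaternary centre as R, and SN2 propargylation of the aluminate enolate occurs anti to the bulky 1-(trimethylsilyl)ethenyl group, setting the adjacent centre as S with the two carbon chains cis.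

Step 4
Reactants: 13 tert-butyl 8-[(1R,2S)-3-oxo-2-(pent-2-yn-1-yl)-1-[1-(trimethylsilyl)ethenyl]cyclopentyl]octanoate
Product: 15 tert-butyl 8-[(1R,5S)-4-oxo-5-(pent-2-yn-1-yl)-1-[1-(trimethylsilyl)ethenyl]cyclopent-2-en-1-yl]octanoate, via lithium enolate 14 (not isolated)
Conditions: LiN(i-Pr)2 (1.05 equiv), THF, −78 °C; then PhS(Cl)=N-t-Bu (1.2 equiv), −78 °C
Reagents that add atoms: none
Why: Kinetic deprotonation at the unhindered α-CH2 and Mukaiyama dehydrogenation with N-tert-butylbenzenesulfinimidoyl chloride (sulfilimine syn-elimination) give the enone; only this direction can desaturate because the other β-carbon is quaternary, and both stereocentres are untouched at −78 °C.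

Step 5
Reactants: 15 tert-butyl 8-[(1R,5S)-4-oxo-5-(pent-2-yn-1-yl)-1-[1-(trimethylsilyl)ethenyl]cyclopent-2-en-1-yl]octanoate
Product: 19 8-[(1R,5S)-1-(acetyloxy)-4-oxo-5-(pent-2-yn-1-yl)cyclopent-2-en-1-yl]octanoic acid, via epoxysilane 16 (not isolated), via methyl ketone 17 (not isolated), via acetate ester 18 (not isolated)
Conditions: mCPBA (3 equiv), TFA (10 equiv), CH2Cl2, 0 °C → rt; then TFA to 25% v/v, 0 °C → rt
Reagents that add atoms: mCPBA, OOC(=O)c1cccc(Cl)c1
Why: Proposed new method: one-pot conversion of a 1-silylvinyl group on a quaternary carbon into a tertiary acetate – the peracid epoxidises the vinylsilane (the alkyne and the electron-poor enone are far slower), TFA opens the epoxysilane at CH2–O to a β-silyl-stabilised cation that loses silicon to give the enol and hence the methyl ketone, a second peracid adds to this ketone and in the Criegee adduct the quaternary allylic ring carbon makes the Baeyer–Villiger 1,2-shift from carbon to oxygen with retention (methyl cannot compete, the conjugated ring ketone is deactivated), and TFA finally removes the tert-butyl group; the closest known reactions are the epoxysilane-to-ketone conversion and the acid-accelerated Baeyer–Villiger oxidation of hindered methyl ketones, which have not been run as one cascade.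

Step 6
Reactants: 19 8-[(1R,5S)-1-(acetyloxy)-4-oxo-5-(pent-2-yn-1-yl)cyclopent-2-en-1-yl]octanoic acid
Product: 20 8-[(1R,5S)-1-(acetyloxy)-4-oxo-5-[(2Z)-pent-2-en-1-yl]cyclopent-2-en-1-yl]octanoic acid
Conditions: H2 (1 atm), Pd/CaCO3 poisoned with Pb(OAc)2 (Lindlar catalyst, 5 wt% Pd), quinoline, EtOAc, rt, stopped at 1.0 equiv H2
Reagents that add atoms: none
Why: Lindlar semi-hydrogenation delivers H2 syn to the alkyne on the Pb-poisoned Pd/CaCO3 surface to give the (Z)-alkene, while the quinoline-moderated catalyst leaves the conjugated ring alkene, the allylic acetate and both stereocentres alone.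

**Compound list**
1 | tert-butyl acetate | CC(=O)OC(C)(C)C | starting material
2 | 6-bromohex-1-ene | C=CCCCCBr | starting material
3 | lithium 1-tert-butoxyethen-1-olate (lithium enolate of 1) | C=C(O[Li])OC(C)(C)C | intermediate
4 | tert-butyl oct-7-enoate | C=CCCCCCC(=O)OC(C)(C)C | intermediate
5 | 3-bromocyclopent-2-en-1-one | O=C1CCC(Br)=C1 | starting material
6 | tert-butyl 8-(9-borabicyclo[3.3.1]nonan-9-yl)octanoate | CC(C)(C)OC(=O)CCCCCCCB1C2CCCC1CCC2 | intermediate
7 | tert-butyl 8-(3-oxocyclopent-1-en-1-yl)octanoate | O=C1CCC(CCCCCCCC(=O)OC(C)(C)C)=C1 | intermediate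
8 | ethynyltrimethylsilane | C#C[Si](C)(C)C | starting material
9 | 1-bromopent-2-yne | CCC#CCBr | starting material
10 | diisobutyl[1-(trimethylsilyl)ethenyl]aluminium | C=C([Si](C)(C)C)[Al](CC(C)C)CC(C)C | intermediate
11 | diisobutylaluminium (3R)-3-(8-tert-butoxy-8-oxooctyl)-3-[1-(trimethylsilyl)ethenyl]cyclopent-1-en-1-olate | CC(C)C[Al](CC(C)C)OC1=C[C@](CCCCCCCC(=O)OC(C)(C)C)(C(=C)[Si](C)(C)C)CC1 | intermediate
12 | lithium methyl(diisobutyl)aluminate of the (3R)-enolate 11 | [Li+].CC(C)C[Al-](C)(CC(C)C)OC1=C[C@](CCCCCCCC(=O)OC(C)(C)C)(C(=C)[Si](C)(C)C)CC1 | intermediate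
13 | tert-butyl 8-[(1R,2S)-3-oxo-2-(pent-2-yn-1-yl)-1-[1-(trimethylsilyl)ethenyl]cyclopentyl]octanoate | CCC#CC[C@@H]1C(=O)CC[C@@]1(CCCCCCCC(=O)OC(C)(C)C)C(=C)[Si](C)(C)C | intermediate
14 | lithium (4R,5S)-4-(8-tert-butoxy-8-oxooctyl)-5-(pent-2-yn-1-yl)-4-[1-(trimethylsilyl)ethenyl]cyclopent-1-en-1-olate | CCC#CC[C@@H]1C(O[Li])=CC[C@@]1(CCCCCCCC(=O)OC(C)(C)C)C(=C)[Si](C)(C)C | intermediate
15 | tert-butyl 8-[(1R,5S)-4-oxo-5-(pent-2-yn-1-yl)-1-[1-(trimethylsilyl)ethenyl]cyclopent-2-en-1-yl]octanoate | CCC#CC[C@@H]1C(=O)C=C[C@@]1(CCCCCCCC(=O)OC(C)(C)C)C(=C)[Si](C)(C)C | intermediate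
16 | tert-butyl 8-[(1R,5S)-4-oxo-5-(pent-2-yn-1-yl)-1-[(2RS)-2-(trimethylsilyl)oxiran-2-yl]cyclopent-2-en-1-yl]octanoate | CCC#CC[C@@H]1C(=O)C=C[C@@]1(CCCCCCCC(=O)OC(C)(C)C)C2(CO2)[Si](C)(C)C | intermediate
17 | tert-butyl 8-[(1R,5S)-1-acetyl-4-oxo-5-(pent-2-yn-1-yl)cyclopent-2-en-1-yl]octanoate | CCC#CC[C@@H]1C(=O)C=C[C@@]1(CCCCCCCC(=O)OC(C)(C)C)C(C)=O | intermediate
18 | tert-butyl 8-[(1R,5S)-1-(acetyloxy)-4-oxo-5-(pent-2-yn-1-yl)cyclopent-2-en-1-yl]octanoate | CCC#CC[C@@H]1C(=O)C=C[C@@]1(CCCCCCCC(=O)OC(C)(C)C)OC(C)=O | intermediate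
19 | 8-[(1R,5S)-1-(acetyloxy)-4-oxo-5-(pent-2-yn-1-yl)cyclopent-2-en-1-yl]octanoic acid | CCC#CC[C@@H]1C(=O)C=C[C@@]1(CCCCCCCC(=O)O)OC(C)=O | intermediate
20 | 8-[(1R,5S)-1-(acetyloxy)-4-oxo-5-[(2Z)-pent-2-en-1-yl]cyclopent-2-en-1-yl]octanoic acid | CC/C=C\C[C@@H]1C(=O)C=C[C@@]1(CCCCCCCC(=O)O)OC(C)=O | target

**Step count**
Total steps: 6. Longest linear sequence: 6 steps (1 → 4 → 7 → 13 → 15 → 19 → 20); 5, 8 and 9 enter without separate steps.

**Steps most likely to fail**

Step 5 (the proposed new cascade). The risks are slow oxidation of the alkyne by excess peracid, acid-catalysed epimerisation of the centre next to the ring ketone (the cis-dialkyl isomer is the less stable one), and an incomplete 1,2-shift. The fallback uses known chemistry, sets out from 15 and comes back at 19. The cascade is given up and each event is run as a separate, isolated operation: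
- buffered epoxidation (mCPBA, Na2HPO4, CH2Cl2) to epoxysilane 16;
- epoxysilane-to-ketone conversion (10% aq. H2SO4, THF) to methyl ketone 17;
- a classical buffered Baeyer–Villiger oxidation (CF3CO3H, Na2HPO4, CH2Cl2, 0 °C) to acetate ester 18;
- brief TFA/CH2Cl2 at 0 °C to 19.

No compound outside the list is made (F0).

Step 3 (conjugate addition with in-pot alkylation). The risks are low enantioselectivity with the long-chain substrate and a sluggish aluminate enolate. The fallback sets out from 7 (with 10) and comes back at 13. The two events are separated: after the conjugate addition the aluminium enolate is trapped with Et3SiOTf and the triethylsilyl enol ether F1 is isolated. Anhydrous BnMe3NF then releases the metal-free benzyltrimethylammonium enolate F2, which is alkylated with 9 (THF, −78 → 0 °C), again anti to the silylvinyl group.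

Step 6 (semi-hydrogenation beside a cyclopentenone and a tertiary allylic acetate). The risks are over-reduction of the ring alkene and hydrogenolysis of the acetate. The fallback sets out from 13 and comes back at 20; it moves the reduction to a stage without enone or acetate and then avoids electrophilic oxidants:
- the same poisoned Pd/CaCO3 reduction on 13 gives (Z)-alkene ketone F3;
- dehydrogenation as in step 4 gives enone F5 through lithium enolate F4;
- TFA removes the silyl group (protodesilylation) and the tert-butyl ester to give vinyl acid F6;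
- Tsuji–Wacker oxidation (PdCl2, CuCl, O2, DMF/H2O), which prefers the terminal vinyl group over the internal (Z)-alkene, gives methyl ketone acid F7;
- Baeyer–Villiger oxidation with Me3SiOOSiMe3/Me3SiOTf, a nucleophilic peroxide that does not epoxidise alkenes, gives 20.

Further compounds
F0 | step 5 | none | none
F1 | step 3 | tert-butyl 8-[(1R)-3-[(triethylsilyl)oxy]-1-[1-(trimethylsilyl)ethenyl]cyclopent-2-en-1-yl]octanoate | CC[Si](CC)(CC)OC1=C[C@](CCCCCCCC(=O)OC(C)(C)C)(C(=C)[Si](C)(C)C)CC1
F2 | step 3 | benzyltrimethylammonium (3R)-3-(8-tert-butoxy-8-oxooctyl)-3-[1-(trimethylsilyl)ethenyl]cyclopent-1-en-1-olate | C[N+](C)(C)Cc1ccccc1.[O-]C1=C[C@](CCCCCCCC(=O)OC(C)(C)C)(C(=C)[Si](C)(C)C)CC1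
F3 | step 6 | tert-butyl 8-[(1R,2S)-3-oxo-2-[(2Z)-pent-2-en-1-yl]-1-[1-(trimethylsilyl)ethenyl]cyclopentyl]octanoate | CC/C=C\C[C@@H]1C(=O)CC[C@@]1(CCCCCCCC(=O)OC(C)(C)C)C(=C)[Si](C)(C)C
F4 | step 6 | lithium (4R,5S)-4-(8-tert-butoxy-8-oxooctyl)-5-[(2Z)-pent-2-en-1-yl]-4-[1-(trimethylsilyl)ethenyl]cyclopent-1-en-1-olate | CC/C=C\C[C@@H]1C(O[Li])=CC[C@@]1(CCCCCCCC(=O)OC(C)(C)C)C(=C)[Si](C)(C)C
F5 | step 6 | tert-butyl 8-[(1R,5S)-4-oxo-5-[(2Z)-pent-2-en-1-yl]-1-[1-(trimethylsilyl)ethenyl]cyclopent-2-en-1-yl]octanoate | CC/C=C\C[C@@H]1C(=O)C=C[C@@]1(CCCCCCCC(=O)OC(C)(C)C)C(=C)[Si](C)(C)C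
F6 | step 6 | 8-[(1R,5S)-1-ethenyl-4-oxo-5-[(2Z)-pent-2-en-1-yl]cyclopent-2-en-1-yl]octanoic acid | CC/C=C\C[C@@H]1C(=O)C=C[C@@]1(CCCCCCCC(=O)O)C=C
F7 | step 6 | 8-[(1R,5S)-1-acetyl-4-oxo-5-[(2Z)-pent-2-en-1-yl]cyclopent-2-en-1-yl]octanoic acid | CC/C=C\C[C@@H]1C(=O)C=C[C@@]1(CCCCCCCC(=O)O)C(C)=O
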